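## Structural features

The target consists of two 2H-chromen-2-one (coumarin) bicycles. Coumarin A carries a hydroxyl at C6 and a methoxy group at C7, coumarin B is an umbelliferone unit, and the only link between them is an ether oxygen from C3 of A to C7 of B. The molecule is flat and has no stereocentre, so the only stereochemical question is the geometry of any open-chain alkene that precedes ring closure. Sensitive points are the two lactones (opened by hydroxide or alkoxide), the free 6-OH (with the 7-OMe an easily oxidised catechol monoether), and the C3–O–aryl unit. In an open-chain precursor that unit is an aryl enol ether that a neighbouring free phenol can attack under acid. The real difficulty is the C3–O bond: C3 is the electron-rich alpha carbon of an alpha-pyrone and will not accept a phenoxide by substitution, and the umbelliferone oxygen is a weak nucleophile. A second demand is that 6-OH and 7-OMe are told apart without ambiguity. The feature used here is that C2 of coumarin A is a lone carbonyl carbon between O1 (a phenolic oxygen on C8a) and C3 (the vinyl carbon bearing the ether oxygen). Taking it out as CO leaves a 2-hydroxyphenyl Z-enol ether in which the C3–O bond already exists, and the remaining benzene ring maps onto vanillin (its hydroxyl becomes O6, its methoxy group the 7-OMe).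

## Logic of the disconnections

16 to 15: only the O–CH2 bond of a methoxymethyl acetal on O6 is cut. The free 6-OH sits para to O1 and would make the carbonylation substrate a hydroquinone that benzoquinone oxidises, so it must be masked. The forward step has to be an acid treatment mild enough for two lactones.

15 to 12: the bonds O1–C2 and C2–C3 are cut and C2 leaves as carbon monoxide. This opens the pyranone ring of coumarin A and reduces the problem to a phenol beside a Z-aryl enol ether. The forward step must carbonylate the phenol, close the ring at the oxygen-bearing vinyl carbon in a 6-endo mode, and leave the enol ether C–O bond intact.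

12 to 11: the O–allyl bond at the future O1 is cut. The phenol has to stay masked while the enol ether is made, because a free ortho phenol beside an alkyne closes to a benzofuran under base. The forward step must remove the mask without acid, hence allyl and zerovalent palladium.

11 to 9 and 10: the vinyl C–O bond (future C3–O) is cut. This is the hardest bond of the target and is best made while C3 is still an alkyne carbon. The gain is two fragments of similar size. The forward step must add the phenol oxygen of 10 to the terminal carbon of 9 in an anti sense, so that the Z geometry results.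

9 to 7: the terminal alkyne carbon is removed, so the triple bond becomes an aldehyde. The forward step is a one-carbon homologation that must tolerate an allyl ether and an acetal.

7 to 6: the O–allyl bond is cut. The forward step is a plain alkylation of a chelated phenol.

6 to 4: the aryl–CHO bond is cut. The forward step must formylate only ortho to the phenol and only at the unhindered ortho position, which is para to the methoxy group.

4 to 2 (through 3): the aryl–O bond of the phenol is traced back to an aryl–CHO bond. The gain is that the 1,2,4-oxygen pattern is taken from a benzaldehyde with fixed regiochemistry, with no hydroxylation of an aromatic C–H bond. The forward step is an oxidative aryl migration that the acetal must survive.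

2 to 1: the O–CH2 bond of the acetal is cut, leaving a commercial phenolic aldehyde. Since 1 has only one hydroxyl, no selective monoprotection is needed.

## Other disconnections considered

Alternative 1: The cut removes O1 from between C8a and C2, which contracts the lactone to the five-membered ketone of the racemic 2-aryloxyindan-1-one A1. Forward, mCPBA would effect a Baeyer–Villiger oxidation of A1 with migration of the aryl carbon to give the racemic dihydrocoumarin A2.
- In favour: the hard C3–O bond becomes an SN2 displacement of an alpha-bromo ketone by 10 at an sp3 carbon. That is easier than forming a vinyl C–O bond, and no CO, no palladium and no alkene geometry are involved. On these points the alternative is the better.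
- Against: A2 is one oxidation level too low, so the C3–C4 double bond must still be introduced next to an electron-rich silylated ring. The oxygen-bearing C2 of A1 also has a high migratory aptitude and could migrate instead of the aryl carbon. The peracid can attack the electron-rich arene, and the silyl ether may not survive the phenoxide displacement.
- Comparison: on structure, the chosen plan gives the coumarin oxidation level directly and A2 does not. On mechanism, both hinge on one selectivity (migrating group there, 6-endo acyl insertion here), and the ring expansion of indanones is the better established of the two. On step economy the two are about equal.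

Alternative 2: The cut removes C4 and O1 together (from DMF) and C2–C3 together (from a ketene silyl acetal), leaving an aryne. Forward, CsF in DMF would convert the silyl aryl triflate A3 into the aryne, DMF would add across it, and the ketene silyl acetal A4 would join and close the pyranone with loss of dimethylamine, giving A5.
- In favour: the whole pyranone is assembled in one flask from three simple parts without a transition metal. The C3–O bond comes from an O-alkylation of 10 with a haloacetate. In convergence and in the ease of the C–O bond it is the better of the two plans.
- Against: A5 is not the target but its 6,7-methylenedioxy analogue. A symmetrical aryne is needed because two remote alkoxy groups would not control the direction of DMF addition to an unsymmetrical one. The acetal would then have to be opened (for example with BCl3) to the catechol A6, and A6 methylated only at O7. That selectivity rests solely on the higher acidity of the 7-OH, and the Lewis acid meets two lactones and an aryl enol ether.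
- Comparison: on structure, the chosen plan fixes 6-OH against 7-OMe from the first step, while this one leaves it to the last. On mechanism, the three-component coupling is known chemistry and safer than the carbonylation. On step economy it is similar once the two corrective steps are counted.

Alternative 3: The cut removes the two bonds of C3 that lead to the umbelliferone oxygen and to C4, so that C3 becomes the carbenoid carbon of the aryl diazoacetate A7. Forward, Rh2(OAc)4 would generate the carbenoid from A7, 10 would insert through its O–H bond, and the resulting enol would add to the ortho aldehyde and lose water, giving A8.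
- In favour: the C3–O bond forms under neutral, mild conditions, there is no alkene geometry to control and no CO. The sequence to A8 is clearly shorter than the chosen one, so in step economy and in how the C–O bond is made the alternative is the better.
- Against: the diazoacetate has to be built on a chelated salicylaldehyde phenol. The carbenoid can be trapped by its own ortho aldehyde oxygen or by the electron-rich ring before the weakly nucleophilic 10 arrives, and carbene dimerisation competes.
- Comparison: on structure, both deliver a 6-O-protected coumarin one deprotection from the target, which is equal. On mechanism, both rely on a cascade whose first event must outrun an intramolecular side reaction, with comparable uncertainty. On step economy the alternative is better.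

Key step: step 8

Remark: the target is taken as drawn (6-hydroxy-7-methoxy, the regioisomer of the daphnoretin pattern). The organopalladium species 13 and 14 are drawn with one acetate ligand; CO and solvent ligands are left out.

Remark: the ring A oxygen pattern is taken from 1, so that no aromatic C–H bond has to be hydroxylated with persulfate and no hydroquinone has to be monoprotected selectively. This costs one step and makes every early step regiochemically unambiguous.

## Route

Step 1
Reactants: 1 vanillin (4-hydroxy-3-methoxybenzaldehyde)
Product: 2 3-methoxy-4-(methoxymethoxy)benzaldehyde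
Conditions: MOMCl, i-Pr2NEt, CH2Cl2, 0 °C to rt
Reagents that add atoms: chloromethyl methyl ether (MOMCl), COCCl
Why: Williamson-type O-alkylation of the phenoxide by the reactive alpha-chloro ether; the acetal is stable to every basic, oxidative and palladium-mediated step that follows and falls to mild acid at the end.

Step 2
Reactants: 2 3-methoxy-4-(methoxymethoxy)benzaldehyde
Product: 4 3-methoxy-4-(methoxymethoxy)phenol, via aryl formate 3 (not isolated)
Conditions: mCPBA, CH2Cl2, 0 °C to rt; then K2CO3 (cat.), MeOH, rt
Reagents that add atoms: mCPBA (3-chloroperoxybenzoic acid), OOC(=O)c1cccc(Cl)c1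
Why: Baeyer–Villiger (Dakin-type) oxidation in which the electron-rich aryl group with a para oxygen migrates in preference to hydride, giving formate 3, which catalytic K2CO3 in MeOH transesterifies to the phenol; the acetal tolerates the weak carboxylic acid that is formed.

Step 3
Reactants: 4 3-methoxy-4-(methoxymethoxy)phenol
Product: 6 2-hydroxy-4-methoxy-5-(methoxymethoxy)benzaldehyde, via salicyl alcohol 5 (not isolated)
Conditions: (CH2O)n, MgCl2, Et3N, MeCN, reflux; aqueous citric acid work-up
Reagents that add atoms: formaldehyde (as paraformaldehyde), C=O
Why: Magnesium-mediated ortho-formylation (Casnati–Skattebøl): the ArOMgCl phenoxide delivers formaldehyde only ortho to oxygen, and of the two ortho positions the unhindered one para to the methoxy group should react; the hydroxymethyl compound 5 is oxidised in the flask by hydride transfer to a second formaldehyde.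

Step 4
Reactants: 6 2-hydroxy-4-methoxy-5-(methoxymethoxy)benzaldehyde
Product: 7 4-methoxy-5-(methoxymethoxy)-2-(prop-2-en-1-yloxy)benzaldehyde
Conditions: allyl bromide, K2CO3, DMF, rt
Reagents that add atoms: allyl bromide, C=CCBr
Why: Williamson etherification of the chelated phenol in a dipolar solvent; allyl is chosen because it survives carbonate at 100 °C and can later be removed without acid.

Step 5
Reactants: 7 4-methoxy-5-(methoxymethoxy)-2-(prop-2-en-1-yloxy)benzaldehyde
Product: 9 1-ethynyl-4-methoxy-5-(methoxymethoxy)-2-(prop-2-en-1-yloxy)benzene, via diazoalkene 8 (not isolated)
Conditions: dimethyl (1-diazo-2-oxopropyl)phosphonate, K2CO3, MeOH, rt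
Reagents that add atoms: dimethyl (1-diazo-2-oxopropyl)phosphonate (Ohira–Bestmann reagent), CC(=O)C(=[N+]=[N-])P(=O)(OC)OC
Why: Seyferth–Gilbert homologation in its Ohira–Bestmann form: methanolysis of the reagent gives the diazomethylphosphonate anion, which olefinates the aldehyde to diazoalkene 8; loss of N2 and a 1,2-hydrogen shift of the alkylidene carbene give the terminal alkyne under conditions that spare the allyl ether and the acetal.

Step 6
Reactants: 9 1-ethynyl-4-methoxy-5-(methoxymethoxy)-2-(prop-2-en-1-yloxy)benzene; 10 umbelliferone (7-hydroxy-2H-chromen-2-one)
Product: 11 7-({(Z)-2-[4-methoxy-5-(methoxymethoxy)-2-(prop-2-en-1-yloxy)phenyl]ethenyl}oxy)-2H-chromen-2-one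
Conditions: 10 (1.5 equiv), Cs2CO3 (0.5 equiv), dry NMP, 100 °C
Reagents that add atoms: none
Why: Base-mediated anti-Markovnikov hydroaryloxylation of an arylacetylene: the phenoxide of 10 adds to the terminal carbon and the aryl-stabilised vinyl anion is protonated trans to the incoming oxygen, so anti addition should give the Z-enol ether as the kinetic product; moderate temperature and a short reaction time are meant to prevent equilibration to the E isomer, and the protected ortho oxygen blocks benzofuran formation.

Step 7
Reactants: 11 7-({(Z)-2-[4-methoxy-5-(methoxymethoxy)-2-(prop-2-en-1-yloxy)phenyl]ethenyl}oxy)-2H-chromen-2-one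
Product: 12 7-({(Z)-2-[2-hydroxy-4-methoxy-5-(methoxymethoxy)phenyl]ethenyl}oxy)-2H-chromen-2-one
Conditions: Pd(PPh3)4 (5 mol %), morpholine, THF, rt
Reagents that add atoms: none
Why: Tsuji–Trost-type deallylation: zerovalent palladium ionises the aryl allyl ether to a pi-allylpalladium phenoxide and morpholine captures the allyl group; the medium stays basic, which protects the acid-sensitive pair of free phenol and enol ether, and 12 is carried on without storage.

Step 8
Reactants: 12 7-({(Z)-2-[2-hydroxy-4-methoxy-5-(methoxymethoxy)phenyl]ethenyl}oxy)-2H-chromen-2-one
Product: 15 7-methoxy-6-(methoxymethoxy)-3-[(2-oxo-2H-chromen-7-yl)oxy]-2H-chromen-2-one, via aryloxycarbonylpalladium acetate 13 (not isolated), via benzylic alkylpalladium acetate 14 (not isolated)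
Conditions: Pd(OAc)2 (10 mol %), 1,4-benzoquinone (2 equiv), NaOAc (20 mol %), CO (5 bar), MeCN, 80 °C
Reagents that add atoms: carbon monoxide, [C-]#[O+]
Why: Proposed new method: Pd(OAc)2 should turn the phenol of 12 into an ArO–Pd–OAc phenoxide, CO inserts to give the aryloxycarbonylpalladium species 13, and this adds syn across the enol ether so that the acyl carbon C2 bonds to the oxygen-bearing C3 and palladium ends on benzylic C4 (14); syn beta-hydride elimination of H3 then creates the C3–C4 double bond of 15 and zerovalent palladium, which benzoquinone returns to divalent palladium. The closest known reactions are the Pd(OAc)2/benzoquinone oxidative cyclocarbonylation of simple 2-vinylphenols to coumarins and the oxidative alkoxycarbonylation of styrenes to cinnamates; what is new is an enol ether as the alkene partner. The pyranone ring closes in a 6-endo-trig mode. No stereocentre remains in 15; the two transient ones in 14 are fixed by syn addition to the Z alkene, which places palladium trans to the aryloxy group and cis to H3, the only arrangement that allows syn beta-hydride elimination, hence the need for the Z isomer. Six-membered closure should be preferred over five-membered closure because palladium becomes benzylic and because the polarised enol ether directs the migrating acyl group to its oxygen-bearing carbon, as in cationic Heck reactions of vinyl ethers. Chemoselectivity is needed against direct attack of the phenol on the enol ether; CO pressure, which keeps palladium carbonylated, and the acetate buffer are meant to secure it. The acetal on O6 keeps the hydroquinone-type ring from being oxidised by benzoquinone.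

Step 9
Reactants: 15 7-methoxy-6-(methoxymethoxy)-3-[(2-oxo-2H-chromen-7-yl)oxy]-2H-chromen-2-one
Product: 16 6-hydroxy-7-methoxy-3-[(2-oxo-2H-chromen-7-yl)oxy]-2H-chromen-2-one
Conditions: HCl (1.25 M in MeOH), THF, rt to 40 °C
Reagents that add atoms: none
Why: Acid-catalysed acetal exchange transfers the methoxymethyl group to methanol, while the lactones, the aryl ether at C3 and the methyl ether are inert to dilute HCl at this temperature.

## Compound list

1 | vanillin (4-hydroxy-3-methoxybenzaldehyde) | COc1cc(C=O)ccc1O | starting material
2 | 3-methoxy-4-(methoxymethoxy)benzaldehyde | COCOc1ccc(C=O)cc1OC | intermediate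
3 | 3-methoxy-4-(methoxymethoxy)phenyl formate | COCOc1ccc(OC=O)cc1OC | intermediate
4 | 3-methoxy-4-(methoxymethoxy)phenol | COCOc1ccc(O)cc1OC | intermediate
5 | 2-(hydroxymethyl)-5-methoxy-4-(methoxymethoxy)phenol (present as its magnesium salt) | COCOc1cc(CO)c(O)cc1OC | intermediate
6 | 2-hydroxy-4-methoxy-5-(methoxymethoxy)benzaldehyde | COCOc1cc(C=O)c(O)cc1OC | intermediate
7 | 4-methoxy-5-(methoxymethoxy)-2-(prop-2-en-1-yloxy)benzaldehyde | C=CCOc1cc(OC)c(OCOC)cc1C=O | intermediate
8 | 1-(2-diazoethenyl)-4-methoxy-5-(methoxymethoxy)-2-(prop-2-en-1-yloxy)benzene | C=CCOc1cc(OC)c(OCOC)cc1C=C=[N+]=[N-] | intermediate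
9 | 1-ethynyl-4-methoxy-5-(methoxymethoxy)-2-(prop-2-en-1-yloxy)benzene | C=CCOc1cc(OC)c(OCOC)cc1C#C | intermediate
10 | umbelliferone (7-hydroxy-2H-chromen-2-one) | O=c1ccc2ccc(O)cc2o1 | starting material
11 | 7-({(Z)-2-[4-methoxy-5-(methoxymethoxy)-2-(prop-2-en-1-yloxy)phenyl]ethenyl}oxy)-2H-chromen-2-one | C=CCOc1cc(OC)c(OCOC)cc1/C=C\Oc1ccc2ccc(=O)oc2c1 | intermediate
12 | 7-({(Z)-2-[2-hydroxy-4-methoxy-5-(methoxymethoxy)phenyl]ethenyl}oxy)-2H-chromen-2-one | COCOc1cc(/C=C\Oc2ccc3ccc(=O)oc3c2)c(O)cc1OC | intermediate
13 | acetato{[5-methoxy-4-(methoxymethoxy)-2-{(Z)-2-[(2-oxo-2H-chromen-7-yl)oxy]ethenyl}phenoxy]carbonyl}palladium (further ligands omitted) | COCOc1cc(/C=C\Oc2ccc3ccc(=O)oc3c2)c(OC(=O)[Pd]OC(C)=O)cc1OC | intermediate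
14 | acetato{7-methoxy-6-(methoxymethoxy)-2-oxo-3-[(2-oxo-2H-chromen-7-yl)oxy]-3,4-dihydro-2H-chromen-4-yl}palladium, racemic, palladium at C4 trans to the aryloxy group at C3 and cis to H3 (further ligands omitted) | COCOc1cc2[C@@H]([Pd]OC(C)=O)[C@H](Oc3ccc4ccc(=O)oc4c3)C(=O)Oc2cc1OC | intermediate
15 | 7-methoxy-6-(methoxymethoxy)-3-[(2-oxo-2H-chromen-7-yl)oxy]-2H-chromen-2-one | COCOc1cc2cc(Oc3ccc4ccc(=O)oc4c3)c(=O)oc2cc1OC | intermediate
16 | 6-hydroxy-7-methoxy-3-[(2-oxo-2H-chromen-7-yl)oxy]-2H-chromen-2-one (CNP0157415.0) | COc1cc2oc(=O)c(Oc3ccc4ccc(=O)oc4c3)cc2cc1O | target

## Step count and least certain steps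

Total steps: 9. Longest linear sequence: 9 steps (1 to 16); 10 is used as purchased and enters at step 6.

Step 8 (key step, proposed new method). Three processes could defeat it.
- The neighbouring phenol may capture the enol ether, by oxypalladation or by acid, before carbonylation. Five-membered ring closure would then expel the umbelliferone oxygen.
- The aryloxide may be lost from 14 by anti elimination, since it stands trans to palladium.
- Ring closure may run through palladation of the vinylic C–H bond instead of acyl insertion. In the Z isomer the position cis to the arene carries the aryloxy group, not hydrogen, so that pathway would stall.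

The fallback is known chemistry, sets out from 10 and 6 and returns at 15. Compound 10 is alkylated with tert-butyl bromoacetate (K2CO3, acetone) to tert-butyl [(2-oxo-2H-chromen-7-yl)oxy]acetate F1. CF3CO2H in CH2Cl2 cleaves the ester to [(2-oxo-2H-chromen-7-yl)oxy]acetic acid F2. F2 is condensed with 6 under Perkin conditions (Ac2O, Et3N, 100 °C): the phenol is acylated to 2-formyl-5-methoxy-4-(methoxymethoxy)phenyl [(2-oxo-2H-chromen-7-yl)oxy]acetate F3, which closes by intramolecular aldol condensation and dehydration to 15, and step 9 follows. This classical access to 3-aryloxycoumarins forms C3–C4 and O1–C2 instead of O1–C2 and C2–C3, and it is shorter than the main line.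

Step 6. The phenoxide of 10 is a weak nucleophile and the alkyne of 9 is electron-rich, so the addition may be slow. Forcing it invites base-mediated isomerisation of the Z-enol ether to the E isomer and opening of the lactone by adventitious hydroxide.

The fallback sets out from 7 (with 10) and returns at 11. Stork–Zhao olefination of 7 with (iodomethyl)triphenylphosphonium iodide and NaN(SiMe3)2 (THF, −78 °C) should give (Z)-1-(2-iodoethenyl)-4-methoxy-5-(methoxymethoxy)-2-(prop-2-en-1-yloxy)benzene F4. Stereoretentive Ullmann-type coupling of F4 with 10 (CuI, N,N-dimethylglycine, Cs2CO3, dioxane, 80 °C) then forms the vinyl C–O bond of 11. The geometry is then set in the olefination, not in the addition.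

Step 3. Formylation may occur in part at the position between the hydroxyl and the methoxy group, and chelation by magnesium at reflux may cause loss of the acetal.

The fallback sets out from 4 and returns at 7, replacing steps 3 and 4. Bromination of 4 with NBS (CH2Cl2, −20 °C) ortho to the hydroxyl and para to the methoxy group gives 2-bromo-5-methoxy-4-(methoxymethoxy)phenol F5. Allylation (allyl bromide, K2CO3, DMF) gives 1-bromo-4-methoxy-5-(methoxymethoxy)-2-(prop-2-en-1-yloxy)benzene F6. Bromine–lithium exchange (n-BuLi, THF, −78 °C) and quenching of the aryllithium with DMF give 7, with no Lewis acid and no heating.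

## Further compounds

F1 | step 8 | tert-butyl [(2-oxo-2H-chromen-7-yl)oxy]acetate | CC(C)(C)OC(=O)COc1ccc2ccc(=O)oc2c1
F2 | step 8 | [(2-oxo-2H-chromen-7-yl)oxy]acetic acid | OC(=O)COc1ccc2ccc(=O)oc2c1
F3 | step 8 | 2-formyl-5-methoxy-4-(methoxymethoxy)phenyl [(2-oxo-2H-chromen-7-yl)oxy]acetate | COCOc1cc(C=O)c(OC(=O)COc2ccc3ccc(=O)oc3c2)cc1OC
F4 | step 6 | (Z)-1-(2-iodoethenyl)-4-methoxy-5-(methoxymethoxy)-2-(prop-2-en-1-yloxy)benzene | C=CCOc1cc(OC)c(OCOC)cc1/C=C\I
F5 | step 3 | 2-bromo-5-methoxy-4-(methoxymethoxy)phenol | COCOc1cc(Br)c(O)cc1OC
F6 | step 3 | 1-bromo-4-methoxy-5-(methoxymethoxy)-2-(prop-2-en-1-yloxy)benzene | C=CCOc1cc(OC)c(OCOC)cc1Br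
A1 | alternative 1 | racemic 5-(tert-butyldimethylsilyloxy)-6-methoxy-2-[(2-oxo-2H-chromen-7-yl)oxy]-2,3-dihydro-1H-inden-1-one | COc1cc2C(=O)C(Oc3ccc4ccc(=O)oc4c3)Cc2cc1O[Si](C)(C)C(C)(C)C
A2 | alternative 1 | racemic 6-(tert-butyldimethylsilyloxy)-7-methoxy-3-[(2-oxo-2H-chromen-7-yl)oxy]chroman-2-one | COc1cc2OC(=O)C(Oc3ccc4ccc(=O)oc4c3)Cc2cc1O[Si](C)(C)C(C)(C)C
A3 | alternative 2 | 6-(trimethylsilyl)-1,3-benzodioxol-5-yl trifluoromethanesulfonate | C[Si](C)(C)c1cc2OCOc2cc1OS(=O)(=O)C(F)(F)F
A4 | alternative 2 | 7-{[2-methoxy-2-(trimethylsilyloxy)ethenyl]oxy}-2H-chromen-2-one (mixture of alkene isomers) | COC(O[Si](C)(C)C)=COc1ccc2ccc(=O)oc2c1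
A5 | alternative 2 | 7-[(2-oxo-2H-chromen-7-yl)oxy]-6H-[1,3]dioxolo[4,5-g]chromen-6-one | O=c1oc2cc3OCOc3cc2cc1Oc1ccc2ccc(=O)oc2c1
A6 | alternative 2 | 6,7-dihydroxy-3-[(2-oxo-2H-chromen-7-yl)oxy]-2H-chromen-2-one | O=c1oc2cc(O)c(O)cc2cc1Oc1ccc2ccc(=O)oc2c1
A7 | alternative 3 | 4-(tert-butyldimethylsilyloxy)-2-formyl-5-methoxyphenyl 2-diazoacetate | COc1cc(OC(=O)C=[N+]=[N-])c(C=O)cc1O[Si](C)(C)C(C)(C)C
A8 | alternative 3 | 6-(tert-butyldimethylsilyloxy)-7-methoxy-3-[(2-oxo-2H-chromen-7-yl)oxy]-2H-chromen-2-one | COc1cc2oc(=O)c(Oc3ccc4ccc(=O)oc4c3)cc2cc1O[Si](C)(C)C(C)(C)C
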